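**Assumption:** The target, 8,3'-dihydroxy-6,7,4',5'-tetramethoxyflavone, has no stereocentre and is achiral, so "single enantiomer" needs no stereocontrol. The only stereo-element on the way, the E-alkene of the chalcone, is erased on cyclisation.

## Retrosynthetic overview
1. Both free OH groups (C8 and C3') are carried as aryl bromides and unmasked together at the end by double Miyaura borylation and oxidation, so no protecting groups are needed.
2. The pyranone ring (ring C) is formed from a 2'-hydroxychalcone by oxidative cyclisation with I2/DMSO. It is the only ring built, since rings A and B are bought.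
3. The chalcone comes from a Claisen–Schmidt condensation of a ring-A acetophenone with commercial 5-bromoveratraldehyde.
4. The ring-A piece comes from regioselective C3' bromination of commercial 2'-hydroxy-4',5'-dimethoxyacetophenone.

## Route

**Step 1**
Reactants: 1 2'-hydroxy-4',5'-dimethoxyacetophenone
Product: 2 3'-bromo-2'-hydroxy-4',5'-dimethoxyacetophenone
Conditions: NBS (1.05 equiv), NH4OAc (10 mol %), MeCN, 0 °C to rt, dark
Reagents that add atoms: N-bromosuccinimide, O=C1CCC(=O)N1Br
Why: This is an electrophilic aromatic bromination. C3' is ortho to both the OH and the 4'-OMe and meta to the acetyl, the para position to OH is blocked, and C6' is deactivated, so ionic NBS conditions give ring bromination rather than α-bromination.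

**Step 2**
Reactants: 2 3'-bromo-2'-hydroxy-4',5'-dimethoxyacetophenone; 3 3-bromo-4,5-dimethoxybenzaldehyde (5-bromoveratraldehyde)
Product: 5 (E)-3-(3-bromo-4,5-dimethoxyphenyl)-1-(3-bromo-2-hydroxy-4,5-dimethoxyphenyl)prop-2-en-1-one, via racemic aldol adduct 4 (not isolated)
Conditions: 50 % aq KOH (5 equiv), EtOH, rt, 24–48 h; then 1 M HCl
Reagents that add atoms: none
Why: This is a Claisen–Schmidt condensation. The non-enolisable aldehyde takes up the methyl ketone enolate, and E1cB loss of water gives the conjugated E-chalcone; aryl bromides and methyl ethers are inert to KOH at rt.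

**Step 3**
Reactants: 5 the (E)-2'-hydroxychalcone
Product: 7 8-bromo-2-(3-bromo-4,5-dimethoxyphenyl)-6,7-dimethoxy-4H-chromen-4-one, via racemic flavanone 6 (not isolated)
Conditions: I2 (10 mol %), DMSO, 130 °C, 2–4 h; aq Na2S2O3 wash
Reagents that add atoms: none
Why: This is the I2/DMSO oxidative cyclisation of a 2'-hydroxychalcone. Oxa-Michael closure gives the flavanone, then α-iodination and loss of HI give the flavone, with DMSO reoxidising HI; there is no free phenol or open activated ring position left to iodinate.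

**Step 4**
Reactants: 7 the 8,3'-dibromoflavone
Product: 9 8-hydroxy-2-(3-hydroxy-4,5-dimethoxyphenyl)-6,7-dimethoxy-4H-chromen-4-one (target), via bis(pinacol boronate) 8 (not isolated)
Conditions: B2pin2 (3 equiv), XPhos Pd G2 (5 mol %), KOAc (6 equiv), 1,4-dioxane, 100 °C; Celite filtration; then 30 % aq H2O2, THF/H2O (acetate-buffered), 0 °C to rt; mild acid work-up
Reagents that add atoms: bis(pinacolato)diboron, CC1(C)OB(OC1(C)C)B1OC(C)(C)C(C)(C)O1 (supplies the Bpin groups of 8); hydrogen peroxide, OO (supplies the two phenol oxygens of 9)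
Why: A double Miyaura borylation with a bulky biaryl phosphine handles the ortho-flanked C8–Br. Ipso-oxidation of the C–B bonds (1,2-aryl migration to peroxide oxygen) then occurs without strong base, so the base-sensitive pyranone and the methyl ethers survive.

## Compound list
1 | 2'-hydroxy-4',5'-dimethoxyacetophenone | CC(=O)c1cc(OC)c(OC)cc1O | starting material
2 | 3'-bromo-2'-hydroxy-4',5'-dimethoxyacetophenone | CC(=O)c1cc(OC)c(OC)c(Br)c1O | intermediate
3 | 3-bromo-4,5-dimethoxybenzaldehyde | O=Cc1cc(Br)c(OC)c(OC)c1 | starting material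
4 | 3-(3-bromo-4,5-dimethoxyphenyl)-1-(3-bromo-2-hydroxy-4,5-dimethoxyphenyl)-3-hydroxypropan-1-one (racemic aldol, not isolated) | O=C(CC(O)c1cc(Br)c(OC)c(OC)c1)c1cc(OC)c(OC)c(Br)c1O | intermediate
5 | (E)-3-(3-bromo-4,5-dimethoxyphenyl)-1-(3-bromo-2-hydroxy-4,5-dimethoxyphenyl)prop-2-en-1-one | O=C(/C=C/c1cc(Br)c(OC)c(OC)c1)c1cc(OC)c(OC)c(Br)c1O | intermediate
6 | 8-bromo-2-(3-bromo-4,5-dimethoxyphenyl)-6,7-dimethoxychroman-4-one (racemic flavanone, not isolated) | O=C1CC(c2cc(Br)c(OC)c(OC)c2)Oc2c(Br)c(OC)c(OC)cc21 | intermediate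
7 | 8-bromo-2-(3-bromo-4,5-dimethoxyphenyl)-6,7-dimethoxy-4H-chromen-4-one | O=c1cc(-c2cc(Br)c(OC)c(OC)c2)oc2c(Br)c(OC)c(OC)cc12 | intermediate
8 | 6,7-dimethoxy-8-(pinacolboryl)-2-[3,4-dimethoxy-5-(pinacolboryl)phenyl]-4H-chromen-4-one (not isolated) | O=c1cc(-c2cc(B3OC(C)(C)C(C)(C)O3)c(OC)c(OC)c2)oc2c(B3OC(C)(C)C(C)(C)O3)c(OC)c(OC)cc12 | intermediate
9 | 8-hydroxy-2-(3-hydroxy-4,5-dimethoxyphenyl)-6,7-dimethoxy-4H-chromen-4-one | COc1cc(-c2cc(=O)c3cc(OC)c(OC)c(O)c3o2)cc(O)c1OC | target

**Total step count:** 4. **Longest linear sequence:** 4 (1 → 2 → 5 → 7 → 9).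

## Three steps most likely to fail, with fallbacks

**Step 4.** The risks are slow borylation or hydrodebromination at the doubly ortho-flanked C8–Br, and over-oxidation.
- This fallback sets out from 2 and comes back at 9. It installs the oxygens before the ring is built and carries them as benzyl ethers.
- Compound 2 is hydroxylated as an ortho-bromophenol with aq NaOH and Cu powder/CuSO4 at reflux under N2 (the 5-bromovanillin to 5-hydroxyvanillin type reaction). This gives 2',3'-dihydroxy-4',5'-dimethoxyacetophenone F1.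
- BnBr (1 equiv) and K2CO3 in acetone alkylate only the non-chelated 3'-OH, giving 3'-benzyloxy-2'-hydroxy-4',5'-dimethoxyacetophenone F2.
- Commercial 3-hydroxy-4,5-dimethoxybenzaldehyde is benzylated in the same way to 3-benzyloxy-4,5-dimethoxybenzaldehyde F3.
- KOH/EtOH condensation of F2 with F3 gives the dibenzyloxy chalcone F4.
- I2/DMSO then gives 8-benzyloxy-2-(3-benzyloxy-4,5-dimethoxyphenyl)-6,7-dimethoxy-4H-chromen-4-one F5.
- Hydrogenolysis (H2 1 atm, Pd/C, EtOAc/MeOH) gives 9.

**Step 3.** The risks are demethylation or tar formation at 130 °C, and incomplete dehydrogenation.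
- This fallback sets out from 5 and comes back at 7. It separates ring closure from oxidation and replaces halogenation/elimination by hydride abstraction.
- Compound 5 is isomerised with NaOAc in refluxing EtOH, and the flavanone 6 is isolated this time.
- Compound 6 is then dehydrogenated with DDQ in refluxing dioxane to 7.
- No new compound is made.

**Step 2.** The risks are sluggish enolate chemistry of the hindered bromophenolate ketone, and Cannizzaro loss of 3.
- This fallback sets out from 2 and 3 and comes back at 7. It is a redox-neutral Baker–Venkataraman sequence that bypasses the chalcone altogether.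
- Compound 3 is oxidised (Pinnick: NaClO2, NaH2PO4, 2-methyl-2-butene) to 3-bromo-4,5-dimethoxybenzoic acid F6.
- SOCl2 converts F6 to 3-bromo-4,5-dimethoxybenzoyl chloride F7.
- F7 acylates the phenol of 2 in pyridine with DMAP, giving the aryl ester F8.
- KOH in pyridine at 50 °C causes O-to-C acyl migration to the 1,3-diketone F9.
- H2SO4 in AcOH cyclodehydrates F9 to 7.

## Further compounds
F1 | step 4 | 2',3'-dihydroxy-4',5'-dimethoxyacetophenone | CC(=O)c1cc(OC)c(OC)c(O)c1O
F2 | step 4 | 3'-benzyloxy-2'-hydroxy-4',5'-dimethoxyacetophenone | CC(=O)c1cc(OC)c(OC)c(OCc2ccccc2)c1O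
F3 | step 4 | 3-benzyloxy-4,5-dimethoxybenzaldehyde | O=Cc1cc(OCc2ccccc2)c(OC)c(OC)c1
F4 | step 4 | (E)-3-(3-benzyloxy-4,5-dimethoxyphenyl)-1-(3-benzyloxy-2-hydroxy-4,5-dimethoxyphenyl)prop-2-en-1-one | O=C(/C=C/c1cc(OCc2ccccc2)c(OC)c(OC)c1)c1cc(OC)c(OC)c(OCc2ccccc2)c1O
F5 | step 4 | 8-benzyloxy-2-(3-benzyloxy-4,5-dimethoxyphenyl)-6,7-dimethoxy-4H-chromen-4-one | O=c1cc(-c2cc(OCc3ccccc3)c(OC)c(OC)c2)oc2c(OCc3ccccc3)c(OC)c(OC)cc12
F0 | step 3 | none | none
F6 | step 2 | 3-bromo-4,5-dimethoxybenzoic acid | O=C(O)c1cc(Br)c(OC)c(OC)c1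
F7 | step 2 | 3-bromo-4,5-dimethoxybenzoyl chloride | O=C(Cl)c1cc(Br)c(OC)c(OC)c1
F8 | step 2 | 2-acetyl-6-bromo-4,5-dimethoxyphenyl 3-bromo-4,5-dimethoxybenzoate | CC(=O)c1cc(OC)c(OC)c(Br)c1OC(=O)c1cc(Br)c(OC)c(OC)c1
F9 | step 2 | 1-(3-bromo-2-hydroxy-4,5-dimethoxyphenyl)-3-(3-bromo-4,5-dimethoxyphenyl)propane-1,3-dione | O=C(CC(=O)c1cc(Br)c(OC)c(OC)c1)c1cc(OC)c(OC)c(Br)c1O
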